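A direct plan would build both rings as aromatic acylphloroglucinols: ring A monomer A1 (butanoyl, prenyl) and ring B monomer A2 (acetyl, methyl).
It would join them through a Mannich base and an ortho-quinone methide to the fully aromatic methylene-bridged dimer A3.
It would end with a catalytic enantioselective dearomatising allylic C-geranylation (Tsuji–Trost type) of A3 at the methyl-bearing carbon of ring B.
Its weakest steps would be:
(a) the final geranylation, which would leave the only stereocentre to an untested catalyst that must tell apart two faces of ring B differing only by acetyl against arylmethyl two bonds away; O-alkylation and attack at the prenyl-bearing carbon of ring A would compete, and all of this would be risked on the most precious intermediate;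
(b) the single C-prenylation of the acylphloroglucinol with prenyl bromide in aqueous alkali, which would be statistical (mono-, bis- and O-alkylation), so that the supply of ring A would rest on a separation.

**Plan of the new route**
Feature used: in ring B the stereocentre C4 (methyl, geranyl) sits between C3 and C5 and is stereogenic only because C3 is bonded to the acetyl-bearing C2 and C5 to the bridge-bearing C6; C3–C4–C5 is a methyl(geranyl)malonyl unit and C6–C1–C2(–COCH3) an acetylacetone unit.
Retrosynthesis: first the bridge bond CH2–C6 of ring B is cut (ortho-quinone methide of ring A plus the ring B enol); then in ring B the bonds C2–C3 (Claisen ring closure) and C5–C6 (acylation of the acetylacetone dianion) are cut, which leads to acetylacetone and an open-chain (R)-methyl(geranyl)malonic half-ester with two chemically different carboxyl carbons.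
Order of the rings: ring A is phloroglucinol itself, substituted by two directed lithiations; ring B is closed from the open chain only in step 4 and is never aromatic; the two rings meet in the last step, so no aromatic dimer occurs.
The stereocentre is made on an achiral dimethyl malonate by enzymatic desymmetrisation and carried into ring B by the order of the two acylations, so no dearomatisation and no late asymmetric step is needed; the prenyl group is placed by lithiation of a C3-symmetric ether, so no statistical alkylation occurs.

Key step: step 4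

Assumption: pig liver esterase is taken to hydrolyse the dimethyl malonate of step 1 in the sense known for 2-methylmalonates with long lipophilic chains, which gives the (R)-half-ester; the sign would be checked before step 3.

"Geranyl" below means (2E)-3,7-dimethylocta-2,6-dien-1-yl.

Step 1
Reactants: 1 dimethyl 2-methylpropanedioate (dimethyl methylmalonate); 2 geranyl bromide [(2E)-1-bromo-3,7-dimethylocta-2,6-diene]
Product: 3 dimethyl 2-[(2E)-3,7-dimethylocta-2,6-dien-1-yl]-2-methylpropanedioate
Conditions: NaH (1.05 equiv), THF, 0 °C; then 2 (1.0 equiv), 0 °C to rt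
Reagents that add atoms: none
Why: Malonic ester alkylation (SN2 of the sodium enolate of 1 at the primary allylic bromide, which keeps the E alkene); the product has two identical ester groups and is achiral.

Step 2
Reactants: 3 dimethyl 2-[(2E)-3,7-dimethylocta-2,6-dien-1-yl]-2-methylpropanedioate
Product: 4 (2R)-2-[(2E)-3,7-dimethylocta-2,6-dien-1-yl]-3-methoxy-2-methyl-3-oxopropanoic acid
Conditions: pig liver esterase, 0.1 M phosphate buffer pH 7.5/DMSO 9:1, 25 °C, pH-stat (1 M NaOH, 1.0 equiv); 1 M HCl to pH 2; if needed one crystallisation of the 1-phenylethylammonium salt (amine of the handedness that crystallises with the (R)-half-ester), then 1 M HCl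
Reagents that add atoms: water, O
Why: Enzymatic desymmetrisation (hydrolysis of one of two enantiotopic ester groups, a known reaction of dimethyl 2-alkyl-2-methylmalonates): the esterase should bind the long lipophilic geranyl chain in its large hydrophobic pocket and hydrolyse one methoxycarbonyl group, which sets the (R) centre and makes the two carboxyl carbons chemically different; the quaternary half-ester has no α-hydrogen and cannot racemise.

Step 3
Reactants: 4 (2R)-2-[(2E)-3,7-dimethylocta-2,6-dien-1-yl]-3-methoxy-2-methyl-3-oxopropanoic acid; 5 acetylacetone (pentane-2,4-dione)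
Product: 7 methyl (2R)-2-[(2E)-3,7-dimethylocta-2,6-dien-1-yl]-2-methyl-3,5,7-trioxooctanoate, via acyl imidazole 6 (not isolated)
Conditions: 4, 1,1'-carbonyldiimidazole (1.1 equiv), THF, rt, 2 h; separately 5 (3.0 equiv), LiN(i-Pr)2 (6.0 equiv), THF, 0 °C, 30 min; add the solution of 6 at −78 °C, warm to −20 °C; 1 M HCl; used without storage
Reagents that add atoms: 1,1'-carbonyldiimidazole, O=C(n1ccnc1)n1ccnc1 (its imidazolyl group stays only in 6 and leaves again as imidazole)
Why: γ-Acylation of a β-diketone dianion: the acid is activated as acyl imidazole 6 (no ketene and no enolisation are possible because the α-carbon is quaternary), the terminal carbanion of the acetylacetone dianion attacks it in preference to the less electrophilic methyl ester, and the triketone is at once protected as its enolate; this forms the bond that becomes C5–C6 of ring B and leaves the stereocentre untouched.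

Step 4
Reactants: 7 methyl (2R)-2-[(2E)-3,7-dimethylocta-2,6-dien-1-yl]-2-methyl-3,5,7-trioxooctanoate
Product: 8 (4R)-2-acetyl-4-[(2E)-3,7-dimethylocta-2,6-dien-1-yl]-3,5-dihydroxy-4-methylcyclohexa-2,5-dien-1-one (ring B, with H at C6)
Conditions: KOt-Bu (3.0 equiv), THF, 0 °C to 40 °C; then cold 1 M HCl
Reagents that add atoms: none
Why: KOt-Bu turns 7 into its dianion, and the diketonate carbon C6 (octanoate numbering, the former central carbon of acetylacetone) adds to the ester carbonyl C1 and expels methoxide, an intramolecular Claisen (Dieckmann) condensation of the kind that converts 3,5,7-triketo esters into acylphloroglucinols and 2,2-dialkyl-3,5-dioxo esters into syncarpic-acid-type triones. Ring B closes in the 6-(enolendo)-exo-trig mode through the bond that becomes C2–C3 of the target, chain carbons C1–C6 becoming the ring and C7–C8 the acetyl group; because C2 of 7 is quaternary the ring cannot aromatise and stays the enolised triketone. No stereocentre is created: C2 of 7 becomes C4 of 8 with its four bonds intact, and it reads (R) in the ring because the former ester carbon ends next to the acetyl-bearing carbon and the former acid carbon next to C6–H, so the controlling element is the constitution of 7 (which carboxyl carbon was acylated first), and the reverse order would give the enantiomer. The selectivity needed is C-acylation at C6 over other closures: C4 could only form a four-membered ring, the methyl C8 is not deprotonated by this base so the aldol closure onto C3 does not start, and any O-acylated pyran-2,4-dione should be returned to the C-acylated product under the same conditions because the doubly stabilised triketone enolate is the thermodynamic sink. A bulky non-nucleophilic base is chosen because free methoxide in methanol could cleave the C3–C4 bond by retro-Claisen reaction to the achiral malonate 3 and so erase the stereocentre.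

Step 5
Reactants: 9 phloroglucinol (benzene-1,3,5-triol)
Product: 10 1,3,5-tris(methoxymethoxy)benzene
Conditions: NaH (3.6 equiv), MOMCl (3.6 equiv), DMF, 0 °C to rt
Reagents that add atoms: chloromethyl methyl ether (MOMCl), COCCl
Why: Williamson-type O-alkylation of the phenoxide with a hard electrophile; the three MOM ethers protect the phenols and serve as directing groups for the next two steps.

Step 6
Reactants: 10 1,3,5-tris(methoxymethoxy)benzene; 11 prenyl bromide (1-bromo-3-methylbut-2-ene)
Product: 12 1,3,5-tris(methoxymethoxy)-2-(3-methylbut-2-en-1-yl)benzene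
Conditions: n-BuLi (1.1 equiv), THF, 0 °C, 1 h; CuBr·SMe2 (0.1 equiv), then 11 (1.2 equiv), −78 °C to rt
Reagents that add atoms: none
Why: Directed ortho-metalation at a ring CH flanked by two OMOM groups (all three CH are equivalent, so one aryllithium forms), then CuBr·SMe2-catalysed allylic substitution at the CH2 end of prenyl bromide; one equivalent of base gives exactly one prenyl group, so no statistical C-prenylation of a free phloroglucinol is needed.

Step 7
Reactants: 12 1,3,5-tris(methoxymethoxy)-2-(3-methylbut-2-en-1-yl)benzene; 13 N-methoxy-N-methylbutanamide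
Product: 14 1-[2,4,6-tris(methoxymethoxy)-3-(3-methylbut-2-en-1-yl)phenyl]butan-1-one
Conditions: n-BuLi (1.2 equiv), THF, 0 °C, 1 h; then 13 (1.5 equiv), −78 °C to rt; aq. NH4Cl
Reagents that add atoms: none
Why: Second directed ortho-metalation at one of the two equivalent remaining CH groups (each between two OMOM groups, kinetically preferred over the benzylic-allylic CH2), then acylation by the N-methoxy-N-methylamide, whose chelated tetrahedral intermediate stops at the ketone (Weinreb ketone synthesis).

Step 8
Reactants: 14 1-[2,4,6-tris(methoxymethoxy)-3-(3-methylbut-2-en-1-yl)phenyl]butan-1-one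
Product: 15 1-[2,4,6-trihydroxy-3-(3-methylbut-2-en-1-yl)phenyl]butan-1-one (ring A monomer)
Conditions: 3 M aq. HCl/MeOH (1:10), 40 °C, followed to completion and stopped at once
Reagents that add atoms: none
Why: Acid-catalysed methanolysis of the three acetals (MOM removal), kept mild and short so that the prenyl alkene is not protonated and does not cyclise onto a neighbouring phenol.

Step 9
Reactants: 15 1-[2,4,6-trihydroxy-3-(3-methylbut-2-en-1-yl)phenyl]butan-1-one; 8 (4R)-2-acetyl-4-[(2E)-3,7-dimethylocta-2,6-dien-1-yl]-3,5-dihydroxy-4-methylcyclohexa-2,5-dien-1-one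
Product: 18 (4R)-2-acetyl-6-{[3-butanoyl-2,4,6-trihydroxy-5-(3-methylbut-2-en-1-yl)phenyl]methyl}-4-[(2E)-3,7-dimethylocta-2,6-dien-1-yl]-3,5-dihydroxy-4-methylcyclohexa-2,5-dien-1-one (CNP0227753.1), via Mannich base 16 (not isolated), via ortho-quinone methide 17 (not isolated)
Conditions: 15 (1.05 equiv), 37% aq. CH2O (1.05 equiv), 40% aq. Me2NH (1.1 equiv), EtOH, 0 °C to rt; evaporate; then 8 (1.0 equiv), 1,4-dioxane, 90 °C, N2 sweep
Reagents that add atoms: formaldehyde, C=O; dimethylamine, CNC (its atoms stay only in 16 and leave again as the free amine)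
Why: Mannich aminomethylation at the only free ring carbon of 15; then the vinylogous acid 8 protonates the benzylic amine, dimethylamine leaves to give ortho-quinone methide 17, and the enolate of 8 adds through C6, its only nucleophilic ring carbon (Michael addition; any O-adduct re-ionises), which forms the methylene bridge without touching the quaternary C4; no stereocentre is formed.

**Compound list**
1 | dimethyl 2-methylpropanedioate (dimethyl methylmalonate) | COC(=O)C(C)C(=O)OC | starting material
2 | geranyl bromide [(2E)-1-bromo-3,7-dimethylocta-2,6-diene] | BrC/C=C(\C)CCC=C(C)C | starting material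
3 | dimethyl 2-[(2E)-3,7-dimethylocta-2,6-dien-1-yl]-2-methylpropanedioate | COC(=O)C(C)(C/C=C(\C)CCC=C(C)C)C(=O)OC | intermediate
4 | (2R)-2-[(2E)-3,7-dimethylocta-2,6-dien-1-yl]-3-methoxy-2-methyl-3-oxopropanoic acid | OC(=O)[C@@](C)(C/C=C(\C)CCC=C(C)C)C(=O)OC | intermediate
5 | acetylacetone (pentane-2,4-dione) | CC(=O)CC(C)=O | starting material
6 | methyl (2R)-2-[(2E)-3,7-dimethylocta-2,6-dien-1-yl]-3-(1H-imidazol-1-yl)-2-methyl-3-oxopropanoate (acyl imidazole, not isolated) | O=C(n1ccnc1)[C@@](C)(C/C=C(\C)CCC=C(C)C)C(=O)OC | intermediate
7 | methyl (2R)-2-[(2E)-3,7-dimethylocta-2,6-dien-1-yl]-2-methyl-3,5,7-trioxooctanoate | CC(=O)CC(=O)CC(=O)[C@@](C)(C/C=C(\C)CCC=C(C)C)C(=O)OC | intermediate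
8 | (4R)-2-acetyl-4-[(2E)-3,7-dimethylocta-2,6-dien-1-yl]-3,5-dihydroxy-4-methylcyclohexa-2,5-dien-1-one | C1=C(O)[C@@](C)(C/C=C(\C)CCC=C(C)C)C(O)=C(C(C)=O)C1=O | intermediate
9 | phloroglucinol (benzene-1,3,5-triol) | Oc1cc(O)cc(O)c1 | starting material
10 | 1,3,5-tris(methoxymethoxy)benzene | COCOc1cc(OCOC)cc(OCOC)c1 | intermediate
11 | prenyl bromide (1-bromo-3-methylbut-2-ene) | CC(C)=CCBr | starting material
12 | 1,3,5-tris(methoxymethoxy)-2-(3-methylbut-2-en-1-yl)benzene | COCOc1cc(OCOC)c(CC=C(C)C)c(OCOC)c1 | intermediate
13 | N-methoxy-N-methylbutanamide | CCCC(=O)N(C)OC | starting material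
14 | 1-[2,4,6-tris(methoxymethoxy)-3-(3-methylbut-2-en-1-yl)phenyl]butan-1-one | CCCC(=O)c1c(OCOC)cc(OCOC)c(CC=C(C)C)c1OCOC | intermediate
15 | 1-[2,4,6-trihydroxy-3-(3-methylbut-2-en-1-yl)phenyl]butan-1-one | CCCC(=O)c1c(O)cc(O)c(CC=C(C)C)c1O | intermediate
16 | 1-[3-[(dimethylamino)methyl]-2,4,6-trihydroxy-5-(3-methylbut-2-en-1-yl)phenyl]butan-1-one (Mannich base, not isolated) | CCCC(=O)c1c(O)c(CC=C(C)C)c(O)c(CN(C)C)c1O | intermediate
17 | 2-butanoyl-3,5-dihydroxy-6-methylidene-4-(3-methylbut-2-en-1-yl)cyclohexa-2,4-dien-1-one (ortho-quinone methide, not isolated) | CCCC(=O)C1=C(O)C(CC=C(C)C)=C(O)C(=C)C1=O | intermediate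
18 | (4R)-2-acetyl-6-{[3-butanoyl-2,4,6-trihydroxy-5-(3-methylbut-2-en-1-yl)phenyl]methyl}-4-[(2E)-3,7-dimethylocta-2,6-dien-1-yl]-3,5-dihydroxy-4-methylcyclohexa-2,5-dien-1-one | CCCC(=O)c1c(O)c(CC=C(C)C)c(O)c(CC2=C(O)[C@@](C)(C/C=C(\C)CCC=C(C)C)C(O)=C(C(C)=O)C2=O)c1O | target

Total step count: 9. Longest linear sequence: 5 steps (steps 1–4 and 9, or steps 5–9).

**Steps most likely to fail**

Step 2. The esterase may discriminate the two enantiotopic methoxycarbonyl groups of the long, branched substrate poorly or in the opposite sense, or turn it over slowly. The fallback is an asymmetric phase-transfer alkylation that sets out from 2 and comes back at 4. 2,2,5-Trimethyl-1,3-dioxane-4,6-dione would be opened with tert-butanol (reflux) to 3-tert-butoxy-2-methyl-3-oxopropanoic acid F1. Esterification with 2,2-diphenylethanol (EDC·HCl, DMAP, CH2Cl2) would give 1-tert-butyl 3-(2,2-diphenylethyl) 2-methylpropanedioate F2. Alkylation with 2 under phase-transfer conditions (50% aq. KOH, toluene, −40 °C, 5 mol % of that enantiomer of 3,4,5-trifluorophenyl-NAS bromide which leads to the (S) product) should give 1-tert-butyl 3-(2,2-diphenylethyl) (2S)-2-geranyl-2-methylpropanedioate F3. KOH/MeOH would cleave only the diphenylethyl ester to (2S)-3-tert-butoxy-2-geranyl-2-methyl-3-oxopropanoic acid F4. MeI/K2CO3 (DMF) would give 1-tert-butyl 3-methyl (2S)-2-geranyl-2-methylpropanedioate F5, and TMSOTf/2,6-lutidine (CH2Cl2, 0 °C, aqueous work-up) would remove the tert-butyl group to give 4. The (S) descriptors of F3–F5 arise only because the tert-butyl ester outranks the other carboxyl group; the spatial arrangement is that of 4.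

Step 4. The stabilised diketonate may fail to close onto the hindered ester, the chain may be cut by retro-Claisen reaction, or O-acylation may persist. The fallback makes the two ring bonds in the opposite order, sets out from 4 and comes back at 8. The free acid of 4 would be esterified (Boc2O, DMAP, t-BuOH) to the tert-butyl methyl diester F5. LiOH (THF/MeOH/H2O, 50 °C) would cleave only the methyl ester to the tert-butyl half-ester acid F4, so that the two carboxyl carbons have changed roles. 1-Chloro-N,N,2-trimethylprop-1-en-1-amine (CH2Cl2, 0 °C) would give tert-butyl (2R)-3-chloro-2-geranyl-2-methyl-3-oxopropanoate F6. C-acylation of the magnesium enolate of 5 (MgCl2, pyridine, CH2Cl2) would give the triacylmethane tert-butyl (2S)-4-acetyl-2-geranyl-2-methyl-3,5-dioxohexanoate F7. LiN(i-Pr)2 (3.3 equiv, THF, −78 to 0 °C) would then close ring B by Dieckmann attack of an acetyl CH2 carbanion on the tert-butyl ester to give 8. Because both the roles of the carboxyl carbons and the order of the acylations are reversed, the same (R) ring configuration should result.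

Step 9. Reversible formation of quinone methides may exchange the methylene bridge between the partners and lead to symmetrical dimers, or the quinone methide may oligomerise before the enol adds. The fallback is a reductive alkylation that sets out from 15 and comes back at 18. Vilsmeier formylation of 15 at its only free ring carbon (POCl3, DMF, EtOAc, 0 °C to rt; aq. NaOAc) would give 3-butanoyl-2,4,6-trihydroxy-5-(3-methylbut-2-en-1-yl)benzaldehyde F8. Condensation of F8 with 8 (L-proline 20 mol %, CH2Cl2/EtOH, rt) would give the Knoevenagel adduct (4S)-2-acetyl-6-{[3-butanoyl-2,4,6-trihydroxy-5-(3-methylbut-2-en-1-yl)phenyl]methylidene}-4-geranyl-3-hydroxy-4-methylcyclohex-2-ene-1,5-dione F9. F9 would be reduced in the same flask by hydride transfer from Hantzsch ester (diethyl 2,6-dimethyl-1,4-dihydropyridine-3,5-dicarboxylate, 1.2 equiv) to 18. The (S) descriptor of F9 again reflects a priority change only.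

**Further compounds**
F1 | step 2 | 3-tert-butoxy-2-methyl-3-oxopropanoic acid | CC(C(=O)O)C(=O)OC(C)(C)C
F2 | step 2 | 1-tert-butyl 3-(2,2-diphenylethyl) 2-methylpropanedioate | CC(C(=O)OC(C)(C)C)C(=O)OCC(c1ccccc1)c1ccccc1
F3 | step 2 | 1-tert-butyl 3-(2,2-diphenylethyl) (2S)-2-[(2E)-3,7-dimethylocta-2,6-dien-1-yl]-2-methylpropanedioate | CC(C)(C)OC(=O)[C@@](C)(C/C=C(\C)CCC=C(C)C)C(=O)OCC(c1ccccc1)c1ccccc1
F4 | step 2 | (2S)-3-tert-butoxy-2-[(2E)-3,7-dimethylocta-2,6-dien-1-yl]-2-methyl-3-oxopropanoic acid | CC(C)(C)OC(=O)[C@@](C)(C/C=C(\C)CCC=C(C)C)C(=O)O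
F5 | step 2 | 1-tert-butyl 3-methyl (2S)-2-[(2E)-3,7-dimethylocta-2,6-dien-1-yl]-2-methylpropanedioate | CC(C)(C)OC(=O)[C@@](C)(C/C=C(\C)CCC=C(C)C)C(=O)OC
F6 | step 4 | tert-butyl (2R)-3-chloro-2-[(2E)-3,7-dimethylocta-2,6-dien-1-yl]-2-methyl-3-oxopropanoate | CC(C)(C)OC(=O)[C@@](C)(C/C=C(\C)CCC=C(C)C)C(Cl)=O
F7 | step 4 | tert-butyl (2S)-4-acetyl-2-[(2E)-3,7-dimethylocta-2,6-dien-1-yl]-2-methyl-3,5-dioxohexanoate | CC(C)(C)OC(=O)[C@@](C)(C/C=C(\C)CCC=C(C)C)C(=O)C(C(C)=O)C(C)=O
F8 | step 9 | 3-butanoyl-2,4,6-trihydroxy-5-(3-methylbut-2-en-1-yl)benzaldehyde | CCCC(=O)c1c(O)c(CC=C(C)C)c(O)c(C=O)c1O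
F9 | step 9 | (4S)-2-acetyl-6-{[3-butanoyl-2,4,6-trihydroxy-5-(3-methylbut-2-en-1-yl)phenyl]methylidene}-4-[(2E)-3,7-dimethylocta-2,6-dien-1-yl]-3-hydroxy-4-methylcyclohex-2-ene-1,5-dione | CCCC(=O)c1c(O)c(CC=C(C)C)c(O)c(C=C2C(=O)[C@@](C)(C/C=C(\C)CCC=C(C)C)C(O)=C(C(C)=O)C2=O)c1O
A1 | direct plan | 1-[2,4,6-trihydroxy-3-(3-methylbut-2-en-1-yl)phenyl]butan-1-one | CCCC(=O)c1c(O)cc(O)c(CC=C(C)C)c1O
A2 | direct plan | 1-(2,4,6-trihydroxy-3-methylphenyl)ethan-1-one | CC(=O)c1c(O)c(C)c(O)cc1O
A3 | direct plan | 1-[3-[(3-acetyl-2,4,6-trihydroxy-5-methylphenyl)methyl]-2,4,6-trihydroxy-5-(3-methylbut-2-en-1-yl)phenyl]butan-1-one | CCCC(=O)c1c(O)c(CC=C(C)C)c(O)c(Cc2c(O)c(C)c(O)c(C(C)=O)c2O)c1O
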